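At early times each run can be reduced to one number, its mean pseudo-first-order constant ln(c₀/c)/t up to the first reading, where c is c(starting material). The mean hides a curve, so the question is what error that makes.

| flask | starting material | free catalyst | time |
|---|---|---|---|
| red | 100 mM | 10.0 mM |  |
| ochre | 150 mM | 10.0 mM |  |
| teal | 100 mM | 5.00 mM |  |
| blue | 100 mM | 10.0 mM | 9.3 h |

- red run (time / h: [starting material] / mM): 0.62: 82.9; 1.2: 71.3; 1.9: 62.0; 2.5: 56.7; 3.1: 51.7
- ochre run (time / h: [starting material] / mM): 0.62: 124.6; 1.2: 104.9; 1.9: 87.9; 2.5: 78.1; 3.1: 71.0
- teal run (time / h: [starting material] / mM): 0.62: 94.7; 1.2: 89.9; 1.9: 85.3; 2.5: 83.1; 3.1: 81.0

(readings scatter by 0.5 mM)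

- Overall: starting material -> target, with free catalyst as catalyst.
- Constant volume, constant temperature.
- Readings of a species count what is bound in complexes too.
- An order is taken over about fifteen percent of the charge, up and down.

* how the opening rate goes with [free catalyst] round the charge of the red run: the exponent of the rate at two percent of starting material gone to target
* how the opening rate goes with [starting material] round the charge of the red run: the exponent of the rate at two percent of starting material gone to target (one fixed amount of target, the same in the runs compared)
* starting material in the blue run at 9.3 h, as a share of the starting material charged

What do the opening constants say? Up to 0.62 h, the red run gives 0.302 h⁻¹, the ochre run 0.299 h⁻¹ and the teal run 0.0878 h⁻¹. Red and ochre read alike, so the opening order in starting material is near one.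

And the catalyst? Teal has half the catalyst of red, and its constant is lower by a factor of 3.44. As an exponent, that reads 1.78.

Is that the order asked for? Not necessarily. That exponent is the mean slope of ln(rate) against ln c(free catalyst) over a twofold step, while the question wants the local slope at the red charge. The two are equal only if the curve is straight on those axes.

Which bent curve, then? I take the simplest one: the rate is proportional to the charge minus a fixed amount. Setting the ratio of the two differences equal to the factor above gives the dead charge, the amount of free catalyst charged that takes no part in the rate, 2.95 mM. The local order at the red charge is then the charge over the charge minus the dead charge, 1.42.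

Where is this weak? Two charges can't tell this curve from a true power, so the offset is my choice and they don't prove it. The window matters less: the readings at 3.1 h give a factor of 3.13 and a local order of 1.36.

The forecast gave 1.85 for the catalyst, against my 1.42, with 0.93 for starting material and 39% for the blue run, and it argued that “Halving the catalyst cuts the early rate about 3.5-fold”.

The flask gives 1.4 for the catalyst, 1.1 for starting material and 40.6% of the charge left in the blue run at 9.3 h, from these steps:

    free catalyst + starting material ⇌ catalyst-substrate complex, settled at all times (35.40 M⁻¹)
    catalyst-substrate complex + starting material ⇌ doubly bound catalyst, settled at all times (3.740 M⁻¹)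
    doubly bound catalyst → target + catalyst-substrate complex (22.39 h⁻¹)
    free catalyst → spent catalyst (1.253 h⁻¹)
    free catalyst + impurity → spent catalyst

Where an amount equal to two percent of the red charge has turned, the rate is 32 mM h⁻¹ in the red run and 47 mM h⁻¹ in the ochre run, which have the same charge of catalyst. My reading of the dead charge leaves an estimated 7.05 mM of live catalyst in the red run and 7.05 mM in the ochre run. The estimated rate per live catalyst is then 4.48 h⁻¹ in the red run and 6.64 h⁻¹ in the ochre run.

The readings are calculated for an exercise; scatter was added.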